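**Assumption:** the target is taken exactly as drawn, i.e. the all-trans (6S,7S,8R) aryltetralin diol (the antipode of the (+)-isolariciresinol series), and benzyl-protected partners 6 and 8 are each made in one step from catalogue compounds.

## Retrosynthetic overview

1. Target diol ⇐ LiAlH4 opening of an all-trans aryltetralin γ-lactone (ent-α-conidendrin type).
2. Tetralin ring (aryl-CH–arene bond and the benzylic stereocentre) ⇐ anodic dehydrogenative cyclisation of a trans-2,3-dibenzyl-γ-butyrolactone via a syringyl p-quinone methide.
3. Dibenzylbutyrolactone ⇐ hydrogenolysis/decarboxylation of an α-benzylated α-(benzyloxycarbonyl) lactone ⇐ one-pot aryl-copper cyclopropane opening and enolate benzylation.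
4. Cyclopropane-fused lactone ⇐ dibenzyl malonate + (S)-epichlorohydrin, the only source of chirality.
5. Ring order: cyclopropane and γ-lactone together, cyclopropane opened, carbocycle closed electrochemically, lactone opened last.

## Route

**Step 1**
Reactants: 1 (S)-epichlorohydrin; 2 dibenzyl malonate
Product: 3 benzyl (1S,5S)-2-oxo-3-oxabicyclo[3.1.0]hexane-1-carboxylate (cis-fused cyclopropane lactone)
Conditions: NaOBn (1.1 equiv, from NaH + BnOH), BnOH–THF, 0 → 65 °C, 16 h
Reagents that add atoms: none
Why: Malonate–epichlorohydrin cyclopropanation/lactonisation cascade (epoxide opening at CH2, re-closure onto CH2Cl, 3-exo-tet opening with one inversion, lactonisation) carries the bought stereocentre into C5, and the cis fusion fixes C1.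

**Step 2**
Reactants: 4 4-bromo-2,6-dimethoxyphenol; 5 benzyl bromide
Product: 6 2-(benzyloxy)-5-bromo-1,3-dimethoxybenzene
Conditions: K2CO3, DMF, 60 °C
Reagents that add atoms: benzyl bromide (5), BrCc1ccccc1
Why: Williamson etherification of the phenol; the aryl bromide is inert.

**Step 3**
Reactants: 7 4-(benzyloxy)-3-methoxybenzyl alcohol
Product: 8 4-(benzyloxy)-3-methoxybenzyl bromide
Conditions: PBr3, CH2Cl2, 0 °C; use fresh
Reagents that add atoms: phosphorus tribromide, BrP(Br)Br
Why: Standard PBr3 bromination of an electron-rich primary benzylic alcohol; the aryl benzyl ether survives.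

**Step 4**
Reactants: 3 cyclopropane lactone; 6 aryl bromide (as its Grignard reagent); 8 benzylic bromide
Product: 9 benzyl (3R,4S)-4-[4-(benzyloxy)-3,5-dimethoxybenzyl]-3-[4-(benzyloxy)-3-methoxybenzyl]-2-oxotetrahydrofuran-3-carboxylate (the two arylmethyl groups trans)
Conditions: 6, Mg, LiCl, THF, 40 °C (1.15 equiv ArMgBr); CuI (15 mol%), 3, THF, −40 → −10 °C; then 8 (1.6 equiv), DMPU, −10 → 40 °C
Reagents that add atoms: none besides reactants 6 and 8
Why: Cu-catalysed homoconjugate (SN2-type) opening of the doubly activated cyclopropane at its CH2 leaves the stereocentre untouched, and the resulting stabilised enolate is C-benzylated in situ anti to the β-substituent (this quaternary configuration is erased in Step 5).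

**Step 5**
Reactants: 9
Product: 10 (3S,4S)-4-(4-hydroxy-3,5-dimethoxybenzyl)-3-(4-hydroxy-3-methoxybenzyl)dihydrofuran-2(3H)-one (trans)
Conditions: H2 (1 atm), 10% Pd/C, EtOAc–EtOH, rt; filter; DMF, 120 °C; then DBU (3 equiv), 60 °C; aq. HCl work-up; recrystallise
Reagents that add atoms: none
Why: Hydrogenolysis of the three benzyl groups gives a malonic half-acid that decarboxylates thermally, and DBU equilibration through the lactone enolate gives the thermodynamically preferred trans-2,3-dibenzyl lactone, so C3 is set by the bought C4 centre.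

**Step 6 (key step)**
Reactants: 10
Product: 11 (3aS,4R,9aS)-6-hydroxy-4-(4-hydroxy-3,5-dimethoxyphenyl)-7-methoxy-3a,4,9,9a-tetrahydronaphtho[2,3-c]furan-1(3H)-one (aryl trans to C3a–CH2O; trans-fused lactone)
Conditions: undivided cell, graphite anode / Pt cathode, Bu4NPF6 (0.1 M), HFIP–CH2Cl2 (4:1), 5 mM, 0 °C, controlled potential at the first anodic wave (ca. +0.8 V vs Ag/AgCl, set by CV), 2.1 F/mol; then TFA (10 mol%), rt, 1 h
Reagents that add atoms: none
Why: Proposed new method: anodic dehydrogenative benzylic C–H arylation, in which the more easily oxidised syringol (ortho and para positions blocked, so no phenoxyl coupling) loses 2 e⁻/2 H⁺ to give a p-quinone methide that HFIP/acid activates for intramolecular Friedel–Crafts attack by the guaiacyl ring para to its OMe through a chair-like transition state with the aryl pseudo-equatorial, giving the 1,2-trans centre under control of the adjacent stereocentre; the closest known reactions are DDQ-mediated oxidative cyclisation of dibenzylbutyrolactones, the acid cyclisation of hydroxymatairesinol to α-conidendrin, and anodic phenol oxidation in HFIP.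

**Step 7**
Reactants: 11
Product: 12 (6S,7S,8R)-8-(4-hydroxy-3,5-dimethoxyphenyl)-6,7-bis(hydroxymethyl)-3-methoxy-5,6,7,8-tetrahydronaphthalen-2-ol (target)
Conditions: LiAlH4 (6 equiv), THF, 0 °C → reflux; Rochelle salt / dilute HCl work-up
Reagents that add atoms: none
Why: Hydride reduction of the γ-lactone to the 1,4-diol (as in α-conidendrin → isolariciresinol) touches no stereocentre; the phenols only consume hydride as phenoxides.

## Compound list

1 | (S)-epichlorohydrin | ClC[C@@H]1CO1 | starting material
2 | dibenzyl malonate | O=C(OCc1ccccc1)CC(=O)OCc1ccccc1 | starting material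
3 | benzyl (1S,5S)-2-oxo-3-oxabicyclo[3.1.0]hexane-1-carboxylate | O=C1OC[C@H]2C[C@@]12C(=O)OCc1ccccc1 | intermediate
4 | 4-bromo-2,6-dimethoxyphenol | COc1cc(Br)cc(OC)c1O | starting material
5 | benzyl bromide | BrCc1ccccc1 | starting material
6 | 2-(benzyloxy)-5-bromo-1,3-dimethoxybenzene | COc1cc(Br)cc(OC)c1OCc1ccccc1 | intermediate
7 | 4-(benzyloxy)-3-methoxybenzyl alcohol | COc1cc(CO)ccc1OCc1ccccc1 | starting material
8 | 4-(benzyloxy)-3-methoxybenzyl bromide | COc1cc(CBr)ccc1OCc1ccccc1 | intermediate
9 | benzyl (3R,4S)-4-[4-(benzyloxy)-3,5-dimethoxybenzyl]-3-[4-(benzyloxy)-3-methoxybenzyl]-2-oxotetrahydrofuran-3-carboxylate | O=C1OC[C@@H](Cc2cc(OC)c(OCc3ccccc3)c(OC)c2)[C@@]1(Cc1ccc(OCc2ccccc2)c(OC)c1)C(=O)OCc1ccccc1 | intermediate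
10 | (3S,4S)-4-(4-hydroxy-3,5-dimethoxybenzyl)-3-(4-hydroxy-3-methoxybenzyl)dihydrofuran-2(3H)-one | O=C1OC[C@@H](Cc2cc(OC)c(O)c(OC)c2)[C@@H]1Cc1ccc(O)c(OC)c1 | intermediate
11 | (3aS,4R,9aS)-6-hydroxy-4-(4-hydroxy-3,5-dimethoxyphenyl)-7-methoxy-3a,4,9,9a-tetrahydronaphtho[2,3-c]furan-1(3H)-one | COc1cc2c(cc1O)[C@@H](c1cc(OC)c(O)c(OC)c1)[C@@H]1COC(=O)[C@H]1C2 | intermediate
12 | (6S,7S,8R)-8-(4-hydroxy-3,5-dimethoxyphenyl)-6,7-bis(hydroxymethyl)-3-methoxy-5,6,7,8-tetrahydronaphthalen-2-ol | COc1cc2c(cc1O)[C@@H](c1cc(OC)c(O)c(OC)c1)[C@H](CO)[C@@H](CO)C2 | target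

## Summary

Total steps: 7. Longest linear sequence: 5 (Steps 1, 4, 5, 6, 7).

Steps most likely to fail:

1. **Step 6 (proposed new anodic cyclisation).** Risks are competing oxidation of the guaiacyl phenol, over-oxidation of the product's own syringol, and intermolecular quinone-methide trapping. Fallback (known chemistry): move to a benzylic-alcohol route. Open the cyclopropane lactone (ethyl ester series) with the Grignard from 1-(benzyloxy)-4-bromo-2-methoxybenzene and remove the ester by Krapcho. Then run an LDA aldol with 4-(benzyloxy)-3,5-dimethoxybenzaldehyde and close the ring by TFA Friedel–Crafts cyclisation of the benzylic alcohol (all-trans aryltetralin lactone). H2/Pd–C and LiAlH4 then give the same target.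

2. **Step 4 (one-pot opening and benzylation).** The magnesium enolate may alkylate sluggishly, and excess Grignard can consume 8. Fallback: use the ethyl ester of 3, quench after ring opening, and remove the ester by Krapcho (LiCl, wet DMSO) to give the simple (S)-β-arylmethyl lactone. Install the vanillyl group by kinetic trans-alkylation of its LiHMDS enolate with 8, then hydrogenolyse to 10.

3. **Step 5 (hydrogenolysis, decarboxylation, equilibration).** Kinetic protonation favours the cis lactone, and equilibration in the presence of two free phenols may be incomplete. Fallback: build the series from diallyl malonate and remove the allyl ester by Pd(0)-catalysed deallylation–decarboxylation while the phenols are still benzylated. Equilibrate the protected lactone to trans with DBU, then hydrogenolyse the two benzyl ethers.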